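**Plan**

1. Retrosynthesis: after removal of the 19 benzyl ethers and of the gallate on the middle unit, ring C of the top epicatechin unit is cut across O1–C2 and C3–C4 (retro oxa-[4+2]). This gives an ortho-quinone methide on top ring A, carried at C8 of the middle unit, and a (Z)-enol gallate. The carbinol that hides the quinone methide is cut at its bond to C8 (aryllithium plus salicylaldehyde), and the remaining dimer at its 4β→8 interflavan bond.
2. Enabling feature: top ring A is a phloroglucinol ring whose O1–C8a–C4a–C4 array is a latent 1-oxadiene. C4 is doubly benzylic (flanked by two trioxygenated rings A) and so easily ionised, C2=C3 with ring B and the 3-O-gallate is a latent β-acyloxystyrene, and only top ring A has a free phenol ortho to that carbon.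
3. Forward: rings C of the middle and bottom units come from (−)-epicatechin and (+)-catechin and are joined by cationic C4→C8 coupling. Top ring A is added to C8 of the middle unit as an aldehyde. Ring C of the top unit is closed last by the cycloaddition, which also brings in ring B and one gallate; esterification and hydrogenolysis finish.
4. Stereochemistry: C2/C3 of the middle and bottom units come from the chiral pool; C4 of the middle unit from attack trans to the axial 3-OH. C2/C3 of the top unit (cis) come from the Z alkene; C4 of the top unit and the absolute sense from the transition-state arrangement under a chiral phosphoric acid.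

Key step: step 11

Remark: the new carbinol carbon in 12 and 13 and the exocyclic double bond of 18 are written without configuration, because both epimers (isomers) are expected and both converge in step 11.

**Route**

Step 1
Reactants: 1 (−)-epicatechin
Product: 2 5,7,3',4'-tetra-O-benzyl-(−)-epicatechin (2R,3R, 3-OH free)
Conditions: BnBr (4.4 equiv), K2CO3, DMF, 0 °C to rt
Reagents that add atoms: benzyl bromide, BrCc1ccccc1
Why: Williamson etherification of the four phenols, which are far more acidic than the secondary 3-OH, under a mild base that should keep C2 epimerisation low; no stereocentre is touched.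

Step 2
Reactants: 2 5,7,3',4'-tetra-O-benzyl-(−)-epicatechin
Product: 3 8-bromo-5,7,3',4'-tetra-O-benzyl-(−)-epicatechin
Conditions: NBS, CH2Cl2, −45 °C to rt
Reagents that add atoms: N-bromosuccinimide, O=C1CCC(=O)N1Br
Why: electrophilic aromatic bromination at C8, the most nucleophilic position of ring A of benzylated flavan-3-ols; the bromine blocks C8 against self-condensation in step 5 and is the handle for step 8.

Step 3
Reactants: 3 8-bromo-5,7,3',4'-tetra-O-benzyl-(−)-epicatechin
Product: 4 8-bromo-4β-(2-ethoxyethoxy)-5,7,3',4'-tetra-O-benzylepicatechin (4-alkoxy trans to the 3-OH)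
Conditions: DDQ, 2-ethoxyethanol, CH2Cl2, rt
Reagents that add atoms: 2-ethoxyethanol, CCOCCO
Why: DDQ benzylic oxidation (hydride abstraction from C4, assisted by the oxygens of ring A) with trapping of the cation by the alcohol trans to the 3-OH; the C4 configuration is of no consequence because C4 is ionised again in step 5.

Step 4
Reactants: 5 (+)-catechin
Product: 6 3,5,7,3',4'-penta-O-benzyl-(+)-catechin (2R,3S)
Conditions: BnBr (5.5 equiv), K2CO3, DMF, rt; then NaH, 0 °C to rt
Reagents that add atoms: benzyl bromide, BrCc1ccccc1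
Why: Williamson etherification, phenols first under carbonate and the 3-OH then as its sodium alkoxide, so that the bottom 3-OH stays masked until the final hydrogenolysis; no stereocentre is touched.

Step 5
Reactants: 4 8-bromo-4β-(2-ethoxyethoxy)-5,7,3',4'-tetra-O-benzylepicatechin; 6 3,5,7,3',4'-penta-O-benzyl-(+)-catechin
Product: 7 8-bromo-5,7,3',4'-tetra-O-benzylepicatechin-(4β→8)-3,5,7,3',4'-penta-O-benzylcatechin (3-OH of the upper unit free)
Conditions: TMSOTf (0.2 equiv), 6 (3 equiv), CH2Cl2, −78 °C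
Reagents that add atoms: none
Why: Lewis-acid ionisation of the 4-alkoxy group gives the C4 benzylic cation, which alkylates C8 of 6 (Friedel–Crafts type interflavan coupling) from the face trans to the axial 3-OH, so that C4 of the middle unit is set 4β, while the bromine prevents self-condensation of 4.

Step 6
Reactants: 8 2,4,6-trihydroxybenzaldehyde
Product: 9 4,6-bis(benzyloxy)-2-hydroxybenzaldehyde
Conditions: BnBr (2.05 equiv), K2CO3, DMF, rt
Reagents that add atoms: benzyl bromide, BrCc1ccccc1
Why: Williamson etherification that should stop at the dibenzyl ether because the last ortho-OH is held in a hydrogen bond to the formyl group.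

Step 7
Reactants: 9 4,6-bis(benzyloxy)-2-hydroxybenzaldehyde
Product: 10 4,6-bis(benzyloxy)-2-(tert-butyldimethylsilyloxy)benzaldehyde
Conditions: TBSCl, imidazole, DMF, rt
Reagents that add atoms: tert-butyldimethylsilyl chloride, CC(C)(C)[Si](C)(C)Cl
Why: silylation of the phenol, so that the aldehyde is not deactivated as a phenoxide towards the aryllithium of step 8 and can be unmasked by fluoride without acid.

Step 8
Reactants: 7 8-bromo-5,7,3',4'-tetra-O-benzylepicatechin-(4β→8)-3,5,7,3',4'-penta-O-benzylcatechin; 10 4,6-bis(benzyloxy)-2-(tert-butyldimethylsilyloxy)benzaldehyde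
Product: 13 8-[(2-hydroxy-4,6-bis(benzyloxy)phenyl)(hydroxy)methyl]-5,7,3',4'-tetra-O-benzylepicatechin-(4β→8)-3,5,7,3',4'-penta-O-benzylcatechin (carbinol epimers), via dilithiated dimer 11 (not isolated), via silyl ether carbinol 12 (not isolated)
Conditions: t-BuLi (3.1 equiv), THF, −78 °C; then 10 (1.5 equiv), −78 to −20 °C; then TBAF, 0 °C; pH 7 buffer work-up, Et3N-deactivated silica
Reagents that add atoms: none
Why: deprotonation of the 3-OH and bromine–lithium exchange give the C8 aryllithium, which undergoes 1,2-addition to the aldehyde, and fluoride then frees the phenol from whichever oxygen holds the silyl group; the carbinol centre forms as an epimer mixture that becomes trigonal in step 11.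

Step 9
Reactants: 14 3,4-bis(benzyloxy)benzaldehyde
Product: 15 1,2-bis(benzyloxy)-4-ethynylbenzene
Conditions: dimethyl (1-diazo-2-oxopropyl)phosphonate, K2CO3, MeOH, rt
Reagents that add atoms: dimethyl (1-diazo-2-oxopropyl)phosphonate, COP(=O)(OC)C(=[N+]=[N-])C(C)=O
Why: Ohira–Bestmann (Seyferth–Gilbert) homologation, in which the diazo carbon becomes the terminal alkyne carbon after loss of dimethyl phosphate and nitrogen and a 1,2-hydride shift.

Step 10
Reactants: 15 1,2-bis(benzyloxy)-4-ethynylbenzene; 16 3,4,5-tris(benzyloxy)benzoic acid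
Product: 17 (Z)-2-[3,4-bis(benzyloxy)phenyl]ethenyl 3,4,5-tris(benzyloxy)benzoate
Conditions: [RuCl2(p-cymene)]2 (1 mol%), P(4-ClC6H4)3 (3 mol%), DMAP (4 mol%), toluene, 60 °C
Reagents that add atoms: none
Why: ruthenium-catalysed anti-Markovnikov hydro-oxycarbonylation of a terminal alkyne through a ruthenium vinylidene, whose attack by the carboxylate at the α-carbon and protonolysis should give the Z enol ester that later fixes the 2,3-cis relation.

Step 11
Reactants: 13 8-[(2-hydroxy-4,6-bis(benzyloxy)phenyl)(hydroxy)methyl] dimer (carbinol epimers); 17 (Z)-2-[3,4-bis(benzyloxy)phenyl]ethenyl 3,4,5-tris(benzyloxy)benzoate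
Product: 19 [5,7,3',4'-tetra-O-benzylepicatechin 3-O-(3,4,5-tri-O-benzylgallate)]-(4β→8)-[5,7,3',4'-tetra-O-benzylepicatechin]-(4β→8)-[3,5,7,3',4'-penta-O-benzylcatechin] (3-OH of the middle unit free; top unit 2,3-cis-3,4-trans, 2R,3R), via ortho-quinone methide 18 (not isolated)
Conditions: (R)-TRIP [(R)-3,3'-bis(2,4,6-triisopropylphenyl)-1,1'-binaphthyl-2,2'-diyl hydrogen phosphate] (10 mol%), 17 (3 equiv), 5 Å MS, toluene (0.01 M, slow addition of 13), 0 °C to rt
Reagents that add atoms: none
Why: Proposed new method: the chiral phosphoric acid should ionise the doubly aryl-stabilised benzhydrol 13 to the ortho-quinone methide 18 (O=C8a–C4a=C4 of the future top unit, held by the phosphate at its carbonyl oxygen), which should take up the (Z)-enol gallate 17 as the 2π partner in an inverse-electron-demand oxa-[4+2] cycloaddition; the closest known reaction type is the phosphoric-acid-catalysed hetero-Diels–Alder reaction of quinone methides from ortho-hydroxybenzhydrols with electron-rich styrenes to give 2,4-diarylchromans, for which a β-acyloxystyrene has not been shown as partner. Ring C of the top unit, the only ring closed, forms by this formal [4+2] cycloaddition through an asynchronous six-membered transition state in which C4–C3 leads and O1–C2 follows, and the regiochemistry follows from the positive charge building up in the dienophile being best held at the benzylic carbon by the para-benzyloxy group of ring B, so that this carbon joins O1 and the acyloxy-bearing carbon joins C4. C2 and C3 take their cis relation from the Z geometry of 17, transferred suprafacially as long as the second bond closes before the C2–C3 bond can rotate, which toluene and low temperature favour by keeping the ion pair tight. C4 should become trans to the 3-gallate through the Z-quinone methide/endo arrangement, in which the perpendicular, di-ortho-oxygenated ring A of the middle unit sits syn to the small carbonyl oxygen and not to the peri benzyloxy group at C5 and lies anti to the galloyloxy group across the first-formed bond (the E-quinone methide/exo arrangement gives the same 3,4-trans product), while the face of C4 that is attacked should be set by the catalyst pocket because the stereocentres of 13 are too remote to decide it. The step needs chemoselectivity for one ring, regioselectivity, 2,3-cis/3,4-trans diastereoselectivity and facial selectivity: the first is secured by the substrate, since the phenol of top ring A is the only free hydroxyl ortho to the carbinol (the flanking oxygens of the middle ring A are O1 and a benzyl ether), the second by ring B, the last two by the alkene geometry and the catalyst, and Friedel–Crafts self-condensation is held back by high dilution and the excess of 17.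

Step 12
Reactants: 19 protected trimer monogallate (3-OH of the middle unit free); 16 3,4,5-tris(benzyloxy)benzoic acid
Product: 20 [5,7,3',4'-tetra-O-benzylepicatechin 3-O-(3,4,5-tri-O-benzylgallate)]-(4β→8)-[5,7,3',4'-tetra-O-benzylepicatechin 3-O-(3,4,5-tri-O-benzylgallate)]-(4β→8)-[3,5,7,3',4'-penta-O-benzylcatechin]
Conditions: DCC, DMAP, CH2Cl2, rt
Reagents that add atoms: none
Why: Steglich esterification of the only free hydroxyl, the axial 3-OH of the middle unit, through the acylpyridinium of the O-acylisourea, with retention at C3 because the C–O bond is not broken.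

Step 13
Reactants: 20 protected trimer digallate
Product: 21 epicatechin 3-O-gallate-(4β→8)-epicatechin 3-O-gallate-(4β→8)-catechin (target)
Conditions: H2 (1 atm), Pd(OH)2/C, THF/MeOH/H2O, rt
Reagents that add atoms: none
Why: hydrogenolysis of the 18 aryl benzyl ethers and the one alkyl benzyl ether, under which the gallate esters, the interflavan bonds and the C2–O1 bonds of flavans are expected to survive, so that no stereocentre is touched.

**Compound list**

1 | (−)-epicatechin | O[C@@H]1Cc2c(O)cc(O)cc2O[C@@H]1c1ccc(O)c(O)c1 | starting material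
2 | 5,7,3',4'-tetra-O-benzyl-(−)-epicatechin | O[C@@H]1Cc2c(OCc3ccccc3)cc(OCc3ccccc3)cc2O[C@@H]1c1ccc(OCc2ccccc2)c(OCc2ccccc2)c1 | intermediate
3 | 8-bromo-5,7,3',4'-tetra-O-benzyl-(−)-epicatechin | O[C@@H]1Cc2c(OCc3ccccc3)cc(OCc3ccccc3)c(Br)c2O[C@@H]1c1ccc(OCc2ccccc2)c(OCc2ccccc2)c1 | intermediate
4 | 8-bromo-4β-(2-ethoxyethoxy)-5,7,3',4'-tetra-O-benzylepicatechin | O[C@@H]1[C@@H](OCCOCC)c2c(OCc3ccccc3)cc(OCc3ccccc3)c(Br)c2O[C@@H]1c1ccc(OCc2ccccc2)c(OCc2ccccc2)c1 | intermediate
5 | (+)-catechin | O[C@H]1Cc2c(O)cc(O)cc2O[C@@H]1c1ccc(O)c(O)c1 | starting material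
6 | 3,5,7,3',4'-penta-O-benzyl-(+)-catechin | O(Cc1ccccc1)[C@H]1Cc2c(OCc3ccccc3)cc(OCc3ccccc3)cc2O[C@@H]1c1ccc(OCc2ccccc2)c(OCc2ccccc2)c1 | intermediate
7 | 8-bromo-5,7,3',4'-tetra-O-benzylepicatechin-(4β→8)-3,5,7,3',4'-penta-O-benzylcatechin | O[C@@H]1[C@@H](c2c(OCc3ccccc3)cc(OCc3ccccc3)c3c2O[C@H](c2ccc(OCc4ccccc4)c(OCc4ccccc4)c2)[C@@H](OCc2ccccc2)C3)c2c(OCc3ccccc3)cc(OCc3ccccc3)c(Br)c2O[C@@H]1c1ccc(OCc2ccccc2)c(OCc2ccccc2)c1 | intermediate
8 | 2,4,6-trihydroxybenzaldehyde | O=Cc1c(O)cc(O)cc1O | starting material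
9 | 4,6-bis(benzyloxy)-2-hydroxybenzaldehyde | O=Cc1c(O)cc(OCc2ccccc2)cc1OCc1ccccc1 | intermediate
10 | 4,6-bis(benzyloxy)-2-(tert-butyldimethylsilyloxy)benzaldehyde | O=Cc1c(O[Si](C)(C)C(C)(C)C)cc(OCc2ccccc2)cc1OCc1ccccc1 | intermediate
11 | dilithiated dimer (8-lithio, 3-O-lithio derivative of 7 without bromine) | [Li]O[C@@H]1[C@@H](c2c(OCc3ccccc3)cc(OCc3ccccc3)c3c2O[C@H](c2ccc(OCc4ccccc4)c(OCc4ccccc4)c2)[C@@H](OCc2ccccc2)C3)c2c(OCc3ccccc3)cc(OCc3ccccc3)c([Li])c2O[C@@H]1c1ccc(OCc2ccccc2)c(OCc2ccccc2)c1 | intermediate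
12 | silyl ether carbinol (adduct of 11 and 10, written in its neutral form; carbinol epimers) | O[C@@H]1[C@@H](c2c(OCc3ccccc3)cc(OCc3ccccc3)c3c2O[C@H](c2ccc(OCc4ccccc4)c(OCc4ccccc4)c2)[C@@H](OCc2ccccc2)C3)c2c(OCc3ccccc3)cc(OCc3ccccc3)c(C(O)c3c(O[Si](C)(C)C(C)(C)C)cc(OCc4ccccc4)cc3OCc3ccccc3)c2O[C@@H]1c1ccc(OCc2ccccc2)c(OCc2ccccc2)c1 | intermediate
13 | 8-[(2-hydroxy-4,6-bis(benzyloxy)phenyl)(hydroxy)methyl]-5,7,3',4'-tetra-O-benzylepicatechin-(4β→8)-3,5,7,3',4'-penta-O-benzylcatechin (carbinol epimers) | O[C@@H]1[C@@H](c2c(OCc3ccccc3)cc(OCc3ccccc3)c3c2O[C@H](c2ccc(OCc4ccccc4)c(OCc4ccccc4)c2)[C@@H](OCc2ccccc2)C3)c2c(OCc3ccccc3)cc(OCc3ccccc3)c(C(O)c3c(O)cc(OCc4ccccc4)cc3OCc3ccccc3)c2O[C@@H]1c1ccc(OCc2ccccc2)c(OCc2ccccc2)c1 | intermediate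
14 | 3,4-bis(benzyloxy)benzaldehyde | O=Cc1ccc(OCc2ccccc2)c(OCc2ccccc2)c1 | starting material
15 | 1,2-bis(benzyloxy)-4-ethynylbenzene | C#Cc1ccc(OCc2ccccc2)c(OCc2ccccc2)c1 | intermediate
16 | 3,4,5-tris(benzyloxy)benzoic acid | OC(=O)c1cc(OCc2ccccc2)c(OCc2ccccc2)c(OCc2ccccc2)c1 | starting material
17 | (Z)-2-[3,4-bis(benzyloxy)phenyl]ethenyl 3,4,5-tris(benzyloxy)benzoate | O=C(O/C=C\c1ccc(OCc2ccccc2)c(OCc2ccccc2)c1)c1cc(OCc2ccccc2)c(OCc2ccccc2)c(OCc2ccccc2)c1 | intermediate
18 | ortho-quinone methide from 13 (6-arylmethylidene-3,5-bis(benzyloxy)cyclohexa-2,4-dien-1-one on C8 of the middle unit) | O[C@@H]1[C@@H](c2c(OCc3ccccc3)cc(OCc3ccccc3)c3c2O[C@H](c2ccc(OCc4ccccc4)c(OCc4ccccc4)c2)[C@@H](OCc2ccccc2)C3)c2c(OCc3ccccc3)cc(OCc3ccccc3)c(C=C3C(=O)C=C(OCc4ccccc4)C=C3OCc3ccccc3)c2O[C@@H]1c1ccc(OCc2ccccc2)c(OCc2ccccc2)c1 | intermediate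
19 | protected trimer monogallate (top unit galloylated, 3-OH of the middle unit free) | O[C@@H]1[C@@H](c2c(OCc3ccccc3)cc(OCc3ccccc3)c3c2O[C@H](c2ccc(OCc4ccccc4)c(OCc4ccccc4)c2)[C@@H](OCc2ccccc2)C3)c2c(OCc3ccccc3)cc(OCc3ccccc3)c([C@H]3c4c(OCc5ccccc5)cc(OCc5ccccc5)cc4O[C@H](c4ccc(OCc5ccccc5)c(OCc5ccccc5)c4)[C@@H]3OC(=O)c3cc(OCc4ccccc4)c(OCc4ccccc4)c(OCc4ccccc4)c3)c2O[C@@H]1c1ccc(OCc2ccccc2)c(OCc2ccccc2)c1 | intermediate
20 | protected trimer digallate (nonadeca-O-benzyl target) | O=C(O[C@@H]1[C@@H](c2c(OCc3ccccc3)cc(OCc3ccccc3)c3c2O[C@H](c2ccc(OCc4ccccc4)c(OCc4ccccc4)c2)[C@@H](OCc2ccccc2)C3)c2c(OCc3ccccc3)cc(OCc3ccccc3)c([C@H]3c4c(OCc5ccccc5)cc(OCc5ccccc5)cc4O[C@H](c4ccc(OCc5ccccc5)c(OCc5ccccc5)c4)[C@@H]3OC(=O)c3cc(OCc4ccccc4)c(OCc4ccccc4)c(OCc4ccccc4)c3)c2O[C@@H]1c1ccc(OCc2ccccc2)c(OCc2ccccc2)c1)c1cc(OCc2ccccc2)c(OCc2ccccc2)c(OCc2ccccc2)c1 | intermediate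
21 | epicatechin 3-O-gallate-(4β→8)-epicatechin 3-O-gallate-(4β→8)-catechin | O=C(O[C@@H]1[C@@H](c2c(O)cc(O)c3c2O[C@H](c2ccc(O)c(O)c2)[C@@H](O)C3)c2c(O)cc(O)c([C@H]3c4c(O)cc(O)cc4O[C@H](c4ccc(O)c(O)c4)[C@@H]3OC(=O)c3cc(O)c(O)c(O)c3)c2O[C@@H]1c1ccc(O)c(O)c1)c1cc(O)c(O)c(O)c1 | target

**Count and risks**

Total step count: 13. Longest linear sequence: 8 steps (1, 2, 3, 5, 8, 11, 12, 13).

Steps most likely to fail:

Step 11 (Proposed new method). What may go wrong: attack on the wrong face of C4 or through the all-cis arrangement, loss of the Z geometry by a stepwise cationic pathway with bond rotation, sluggish addition of the deactivated enol ester to a strongly stabilised quinone methide, and Friedel–Crafts self-condensation of 18. Fallback by known interflavan coupling, setting out from 7 and returning at 20. Bromine–lithium exchange on 7 and protonation (t-BuLi, THF, −78 °C, then MeOH) would give 5,7,3',4'-tetra-O-benzylepicatechin-(4β→8)-3,5,7,3',4'-penta-O-benzylcatechin F1. Steglich esterification with 16 would give its upper-unit 3-O-(tri-O-benzylgallate) F2. Separately, 2 would be esterified with 16 (DCC, DMAP) to 5,7,3',4'-tetra-O-benzylepicatechin 3-O-(tri-O-benzylgallate) F3 and oxidised (DDQ, 2-ethoxyethanol) to its 4β-(2-ethoxyethoxy) ether F4. TMSOTf-mediated coupling of F4 with F2 should occur at the free C8 of the upper unit of F2, with the 3-gallate of F4 directing trans (4β) attack, and give 20 directly.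

Step 8. What may go wrong: proton capture by the hindered aryllithium, or silyl transfer, outrunning its addition to the di-ortho-substituted aldehyde 10. Fallback with inverted roles, setting out from 7 and returning at 13. The aryllithium 11 would be trapped with the small electrophile DMF (excess) to give the 8-formyl dimer F5. Ortho-specific hydroxyalkylation with an excess of bromomagnesium 3,5-bis(benzyloxy)phenoxide F6 (from 3,5-bis(benzyloxy)phenol and EtMgBr, toluene, rt) should then add the phenol ring through its chelated ortho carbon and give 13.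

Step 10. What may go wrong: Markovnikov addition or erosion of the Z geometry, which would pass into the 2,3-relation of the top unit. Fallback by a stereoretentive C–O coupling, setting out from 14 and returning at 17. Stork–Zhao olefination of 14 ((iodomethyl)triphenylphosphonium iodide, NaHMDS, THF, −78 °C) would give (Z)-1,2-bis(benzyloxy)-4-(2-iodoethenyl)benzene F7. Ullmann-type coupling with 16 (CuI, 3,4,7,8-tetramethyl-1,10-phenanthroline, Cs2CO3, toluene, 80 °C), which keeps the alkene geometry, should give 17.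

Further compounds
F1 | step 11 | 5,7,3',4'-tetra-O-benzylepicatechin-(4β→8)-3,5,7,3',4'-penta-O-benzylcatechin | O[C@@H]1[C@@H](c2c(OCc3ccccc3)cc(OCc3ccccc3)c3c2O[C@H](c2ccc(OCc4ccccc4)c(OCc4ccccc4)c2)[C@@H](OCc2ccccc2)C3)c2c(OCc3ccccc3)cc(OCc3ccccc3)cc2O[C@@H]1c1ccc(OCc2ccccc2)c(OCc2ccccc2)c1
F2 | step 11 | upper-unit 3-O-[3,4,5-tris(benzyloxy)benzoate] of F1 | O=C(O[C@@H]1[C@@H](c2c(OCc3ccccc3)cc(OCc3ccccc3)c3c2O[C@H](c2ccc(OCc4ccccc4)c(OCc4ccccc4)c2)[C@@H](OCc2ccccc2)C3)c2c(OCc3ccccc3)cc(OCc3ccccc3)cc2O[C@@H]1c1ccc(OCc2ccccc2)c(OCc2ccccc2)c1)c1cc(OCc2ccccc2)c(OCc2ccccc2)c(OCc2ccccc2)c1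
F3 | step 11 | 5,7,3',4'-tetra-O-benzylepicatechin 3-O-[3,4,5-tris(benzyloxy)benzoate] | O=C(O[C@@H]1Cc2c(OCc3ccccc3)cc(OCc3ccccc3)cc2O[C@@H]1c1ccc(OCc2ccccc2)c(OCc2ccccc2)c1)c1cc(OCc2ccccc2)c(OCc2ccccc2)c(OCc2ccccc2)c1
F4 | step 11 | 4β-(2-ethoxyethoxy)-5,7,3',4'-tetra-O-benzylepicatechin 3-O-[3,4,5-tris(benzyloxy)benzoate] | O=C(O[C@@H]1[C@@H](OCCOCC)c2c(OCc3ccccc3)cc(OCc3ccccc3)cc2O[C@@H]1c1ccc(OCc2ccccc2)c(OCc2ccccc2)c1)c1cc(OCc2ccccc2)c(OCc2ccccc2)c(OCc2ccccc2)c1
F5 | step 8 | 8-formyl-5,7,3',4'-tetra-O-benzylepicatechin-(4β→8)-3,5,7,3',4'-penta-O-benzylcatechin | O[C@@H]1[C@@H](c2c(OCc3ccccc3)cc(OCc3ccccc3)c3c2O[C@H](c2ccc(OCc4ccccc4)c(OCc4ccccc4)c2)[C@@H](OCc2ccccc2)C3)c2c(OCc3ccccc3)cc(OCc3ccccc3)c(C=O)c2O[C@@H]1c1ccc(OCc2ccccc2)c(OCc2ccccc2)c1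
F6 | step 8 | bromomagnesium 3,5-bis(benzyloxy)phenoxide | Br[Mg]Oc1cc(OCc2ccccc2)cc(OCc2ccccc2)c1
F7 | step 10 | (Z)-1,2-bis(benzyloxy)-4-(2-iodoethenyl)benzene | I/C=C\c1ccc(OCc2ccccc2)c(OCc2ccccc2)c1
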